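**Retrosynthetic overview**

1. C3–C4 is cut last: an (E)-vinylstannane made from a C4–C17 terminal alkyne is joined to a (Z)-3-iodo-2-methylacrylamide of the aminonaphthoquinone, then global deprotection.
2. C13–C17 comes from an anti-selective vinylogous Mukaiyama aldol on a C13 aldehyde.
3. Key step: the C6–C7 bond and the C7 centre are made by a boronate 1,2-metallate rearrangement (1,2-shift of the C6 propargylic carbon from boron to C7) between a lithiated C7 carbamate and a chiral propargylic boronic ester.
4. The C8–C12 core comes from a two-directional iridium-catalysed double crotylation of 2-methylpropane-1,3-diol; the two ends are told apart by iodoetherification.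
5. Ring order: the benzo ring of the naphthoquinone (Diels–Alder on benzoquinone, then aromatisation) is the only skeletal ring formed and is made in a side branch; on the chain a tetrahydropyran (iodoether) and then a dioxane (acetonide) are formed temporarily and opened again.

Assumption: chain atoms carry the target numbering C1 (amide C=O) to C17 (CO2H); in step 1 the SEGPHOS antipode is the one that gives the (3R,4R,6R,7R) series (written as R), and racemic 2 is used because its stereocentre is lost in the π-allyl intermediate.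

**Route**

Step 1
Reactants: 1 2-methylpropane-1,3-diol; 2 but-3-en-2-yl acetate (racemic)
Product: 3 (3R,4R,6R,7R)-3,5,7-trimethylnona-1,8-diene-4,6-diol
Conditions: [Ir(cod)Cl]2 (5 mol%), (R)-SEGPHOS (10 mol%), 4-cyano-3-nitrobenzoic acid (20 mol%), Cs2CO3 (40 mol%), 2 (4 equiv), THF, 90 °C
Reagents that add atoms: none
Why: Krische transfer-hydrogenative double crotylation, in which each CH2OH is dehydrogenated in situ and the transient aldehyde is captured by the (E)-σ-crotyliridium complex through a closed chair transition state, so C8/C9 and C11/C12 are formed anti with the catalyst fixing both carbinol centres while 2-methylmalondialdehyde is never free.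

Step 2
Reactants: 3 diene-diol
Product: 4 iodo-tetrahydropyran (O9 closed on C13)
Conditions: I2, NaHCO3, MeCN, −20 → 0 °C
Reagents that add atoms: iodine, II
Why: 6-exo iodoetherification in which only O9 closing on the C13 alkene can use a chair with the C8 chain, 10-Me and 11-OH equatorial (one axial methyl), whereas O11 closing on the C7 alkene needs a 1,3-diaxial pair, so the diastereotopic vinyl groups are differentiated and the new C13 centre (CH2I equatorial) is only temporary.

Step 3
Reactants: 4 iodo-tetrahydropyran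
Product: 6 C7 primary alcohol, via aldehyde 5 (not isolated)
Conditions: OsO4 (2 mol%), NaIO4, 2,6-lutidine, dioxane–H2O, rt; filter; then NaBH4, MeOH, 0 °C
Reagents that add atoms: sodium periodate (oxygen source through catalytic OsO4), [Na+].[O-]I(=O)(=O)=O
Why: Lemieux–Johnson cleavage of the free vinyl group (chosen over ozone, which would attack the alkyl iodide) followed by borohydride reduction gives the C7 alcohol without touching a stereocentre.

Step 4
Reactants: 6 C7 primary alcohol
Product: 7 (2R,3R,4S,5R,6R)-2,4,6-trimethyloct-7-ene-1,3,5-triol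
Conditions: Zn dust, EtOH, reflux
Reagents that add atoms: none
Why: zinc insertion into the C–I bond and β-elimination of the ring alkoxide (Boord/Bernet–Vasella-type reductive opening) returns the C13 vinyl group and the C9 hydroxyl with all stereocentres intact, leaving the two ends chemically different.

Step 5
Reactants: 7 triol
Product: 8 C7 N,N-diisopropylcarbamate
Conditions: iPr2NCOCl (1.1 equiv), Et3N, DMAP (10 mol%), CH2Cl2, 40 °C
Reagents that add atoms: N,N-diisopropylcarbamoyl chloride, CC(C)N(C(C)C)C(Cl)=O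
Why: the hindered carbamoyl chloride acylates the primary hydroxyl much faster than the two flanked secondary ones, installing the Hoppe directing and leaving group.

Step 6
Reactants: 8 carbamate diol
Product: 9 carbamate acetonide
Conditions: 2,2-dimethoxypropane, PPTS (cat.), CH2Cl2, rt
Reagents that add atoms: 2,2-dimethoxypropane, COC(C)(C)OC
Why: acid-catalysed transacetalisation ties the anti-1,3-diol (C9/C11) as its isopropylidene acetal, removing acidic OH groups before the organolithium step.

Step 7
Reactants: 10 ethanol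
Product: 11 ethyl N,N-diisopropylcarbamate
Conditions: iPr2NCOCl, Et3N, CH2Cl2, reflux
Reagents that add atoms: N,N-diisopropylcarbamoyl chloride, CC(C)N(C(C)C)C(Cl)=O
Why: simple O-carbamoylation gives the Hoppe carbamate that will supply C6 and its methyl group.

Step 8
Reactants: 12 ethynyl(trimethyl)silane
Product: 14 (trimethylsilyl)ethynyl pinacol boronate, via lithium acetylide 13 (not isolated)
Conditions: n-BuLi, THF, −78 °C; 2-isopropoxy-4,4,5,5-tetramethyl-1,3,2-dioxaborolane; then HCl·Et2O, −78 °C → rt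
Reagents that add atoms: 2-isopropoxy-4,4,5,5-tetramethyl-1,3,2-dioxaborolane, CC(C)OB1OC(C)(C)C(C)(C)O1
Why: deprotonation of the terminal alkyne, borylation and protonolysis of the resulting borate is the standard route to alkynyl pinacol boronates (C4–C5 unit).

Step 9
Reactants: 11 ethyl N,N-diisopropylcarbamate; 14 alkynyl boronate
Product: 17 (S)-propargylic pinacol boronate, via lithiated carbamate 15 (not isolated), via boronate complex 16 (not isolated)
Conditions: s-BuLi, (+)-sparteine, Et2O, −78 °C, 5 h; 14, −78 °C; then warm to 35 °C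
Reagents that add atoms: none
Why: Hoppe–Aggarwal lithiation–borylation, in which s-BuLi/(+)-sparteine removes the pro-R hydrogen, the configurationally stable carbanion is borylated with retention and the alkynyl group undergoes a 1,2-shift with inversion at carbon as the carbamate leaves, setting the C6 centre (S).

Step 10
Reactants: 9 carbamate acetonide; 17 (S)-propargylic pinacol boronate
Product: 20 C7 secondary pinacol boronate (C4–C13), via lithiated carbamate 18 (not isolated), via boronate complex 19 (not isolated)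
Conditions: s-BuLi (1.3 equiv), (−)-sparteine (1.3 equiv), Et2O, −78 °C, 5 h; 17 (1.5 equiv), −78 °C, 1 h; MgBr2·OEt2, −78 → 35 °C, 12 h
Reagents that add atoms: none
Why: Proposed new method: a lithiation–borylation run with an α-stereogenic secondary propargylic pinacol boronate as the migrating partner of a β-branched polyketide carbamate, a pairing not yet shown, in which (−)-sparteine/s-BuLi removes the pro-S C7–H, the carbanion adds to boron of 17 with retention to give 19, and antiperiplanar 1,2-shift of the C6 propargylic carbon (retention at C6, inversion at C7) expels the carbamate, forming C6–C7 and fixing the C7–B (later C7–O) centre syn to 8-Me and anti to 6-Me, while the three-centre shift cannot reach the alkyne terminus so no allenyl scrambling is expected; closest known reaction type: Hoppe–Aggarwal 1,2-metallate rearrangement of lithiated primary carbamates with secondary alkyl boronic esters.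

Step 11
Reactants: 20 C7 secondary pinacol boronate
Product: 22 C13 aldehyde, via ozonide 21 (not isolated)
Conditions: O3, CH2Cl2, −78 °C; then PPh3, −78 °C → rt
Reagents that add atoms: ozone, [O-][O+]=O
Why: ozonolysis with reductive work-up cleaves the only C=C bond, the silyl alkyne and the alkyl pinacol boronate (carried on as a masked C7 hydroxyl) being inert at −78 °C.

Step 12
Reactants: 23 (E)-2-methylpent-2-enoic acid
Product: 25 N-enoyl oxazolidinone, via mixed anhydride 24 (not isolated)
Conditions: pivaloyl chloride, Et3N, THF, −20 °C; then LiCl, (S)-4-isopropyloxazolidin-2-one, rt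
Reagents that add atoms: (S)-4-isopropyl-1,3-oxazolidin-2-one, CC(C)[C@H]1COC(=O)N1
Why: acylation of the lithium chloride-activated oxazolidinone by the mixed pivalic anhydride is the standard Evans auxiliary attachment and leaves the E-alkene untouched.

Step 13
Reactants: 25 N-enoyl oxazolidinone
Product: 26 vinylketene silyl N,O-acetal
Conditions: NaN(SiMe3)2, THF, −78 °C; TBSCl
Reagents that add atoms: tert-butyldimethylsilyl chloride, CC(C)(C)[Si](C)(C)Cl
Why: γ-deprotonation of the enoyl imide and O-silylation give Kobayashi's (1E,3E)-dienyl silyl N,O-acetal.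

Step 14
Reactants: 22 C13 aldehyde; 26 vinylketene silyl N,O-acetal
Product: 27 aldol adduct (C4–C17 imide)
Conditions: TiCl4 (1 equiv), CH2Cl2, −78 → −40 °C
Reagents that add atoms: none
Why: Kobayashi anti-selective vinylogous Mukaiyama aldol reaction, in which the γ-carbon of 26 attacks the TiCl4-activated aldehyde on the dienyl face remote from the isopropyl group through an open transition state, giving the (E)-enoyl imide with 13-OH/14-Me anti and, under reagent control matched with the Felkin preference of the α-methyl aldehyde, 13-OH syn to 12-Me.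

Step 15
Reactants: 27 aldol adduct
Product: 28 alkyne acid (C4–C17, C7-OH and C13-OH free)
Conditions: LiOH, H2O2 (30% aq.), THF–H2O, 0 °C → rt; MeOH, rt; Na2SO3; 1 M HCl to pH 3
Reagents that add atoms: hydrogen peroxide, OO
Why: lithium hydroperoxide cleaves the imide at the exocyclic carbonyl, the same alkaline peroxide oxidises the C7–B bond to C7–OH with retention, and hydroxide removes the alkynyl silyl group, so three unmaskings happen in one operation.

Step 16
Reactants: 29 3-methylbut-3-en-2-one
Product: 30 2-methyl-3-(triisopropylsilyloxy)buta-1,3-diene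
Conditions: iPr3SiOTf, Et3N, CH2Cl2, 0 °C
Reagents that add atoms: triisopropylsilyl triflate, CC(C)[Si](C(C)C)(C(C)C)OS(=O)(=O)C(F)(F)F
Why: soft enolisation and O-silylation of the methyl ketone give the 2-silyloxy diene.

Step 17
Reactants: 30 silyloxy diene; 31 1,4-benzoquinone
Product: 33 6-methyl-7-(triisopropylsilyloxy)naphthalene-1,4-dione, via cycloadduct 32 (not isolated)
Conditions: toluene, rt, 12 h; then Et3N (cat.), DDQ (2.2 equiv), rt → 60 °C
Reagents that add atoms: none
Why: Diels–Alder reaction of the electron-rich diene with benzoquinone builds the carbocyclic ring and DDQ dehydrogenation of the cis-adduct gives the naphthoquinone, the silyl enol ether becoming the aryl silyl ether.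

Step 18
Reactants: 33 silyloxy naphthoquinone
Product: 34 2-amino-7-methyl-6-(triisopropylsilyloxy)naphthalene-1,4-dione
Conditions: NaN3, AcOH, THF–H2O, rt
Reagents that add atoms: sodium azide, [Na+].[N-]=[N+]=[N-]
Why: conjugate addition of azide at C2 (activated by the C4 carbonyl, the one not deactivated by the para silyloxy donor) followed by loss of N2 from the azidohydroquinone (internal redox) gives the 2-aminoquinone.

Step 19
Reactants: 35 prop-2-yn-1-ol
Product: 37 (Z)-3-iodo-2-methylprop-2-en-1-ol, via vinylmagnesium species 36 (not isolated)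
Conditions: MeMgBr (2.5 equiv), CuI (10 mol%), THF, −10 °C → rt; then I2, −40 °C
Reagents that add atoms: methylmagnesium bromide, C[Mg]Br; iodine, II
Why: copper-catalysed anti-carbomagnesiation of the propargylic alkoxide (chelated vinylmagnesium intermediate) and iodinolysis with retention give the (Z)-iodoalkene that later fixes the C2=C3 geometry.

Step 20
Reactants: 37 (Z)-iodo alcohol
Product: 38 (Z)-3-iodo-2-methylprop-2-enoic acid
Conditions: TEMPO (20 mol%), PhI(OAc)2 (2.2 equiv), MeCN–H2O, rt
Reagents that add atoms: water, O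
Why: TEMPO/PhI(OAc)2 oxidation in aqueous acetonitrile takes the allylic alcohol through the aldehyde hydrate to the acid without Z/E isomerisation.

Step 21
Reactants: 38 (Z)-iodo acid; 34 aminoquinone
Product: 40 (Z)-iodoacrylamide of the aminoquinone, via acid chloride 39 (not isolated)
Conditions: (COCl)2, DMF (cat.), CH2Cl2, 0 °C, evaporate; 34, NaH, THF, 0 °C, then 39, 0 °C → rt
Reagents that add atoms: none
Why: the weakly nucleophilic vinylogous amide is N-acylated as its sodium salt by the acid chloride, the phenol being blocked as its silyl ether.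

Step 22
Reactants: 28 alkyne acid; 40 (Z)-iodoacrylamide
Product: 42 protected target (acetonide and aryl silyl ether), via vinylstannane 41 (not isolated)
Conditions: iPr2NEt (1.1 equiv), Bu3SnH (1.3 equiv), PdCl2(PPh3)2 (3 mol%), THF, 0 °C; then 40, Pd2(dba)3 (5 mol%), AsPh3 (20 mol%), CuI (10 mol%), DMF, rt
Reagents that add atoms: none
Why: palladium-catalysed syn-hydrostannation puts tin on the terminal carbon (E) away from the branched C6, and Stille coupling with the (Z)-iodoacrylamide proceeds with retention at both partners to give the (2Z,4E)-dienamide.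

Step 23
Reactants: 42 protected target
Product: 43 target CNP0489037.1
Conditions: HF (48% aq.), MeCN–H2O, 0 °C → rt
Reagents that add atoms: none
Why: aqueous HF hydrolyses the acetonide and cleaves the aryl silyl ether without affecting the dienamide, the enoic acid or the quinone.

**Compound list**

1 | 2-methylpropane-1,3-diol | CC(CO)CO | starting material
2 | but-3-en-2-yl acetate (racemic) | CC(OC(C)=O)C=C | starting material
3 | (3R,4R,6R,7R)-3,5,7-trimethylnona-1,8-diene-4,6-diol (C7–C13 with two vinyl ends; both arms identical) | C=C[C@@H](C)[C@@H](O)C(C)[C@H](O)[C@H](C)C=C | intermediate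
4 | iodo-tetrahydropyran: ring O9–C9–C10–C11–C12–C13, with 13-CH2I, 11-OH, 10-Me and the 9-(but-3-en-2-yl) chain equatorial, 12-Me axial; C8–C12 as in 3 | C=C[C@@H](C)[C@H]1O[C@@H](CI)[C@@H](C)[C@@H](O)[C@@H]1C | intermediate
5 | C7 aldehyde of 4 (vinyl cleaved to CHO), not isolated | O=C[C@@H](C)[C@H]1O[C@@H](CI)[C@@H](C)[C@@H](O)[C@@H]1C | intermediate
6 | C7 primary alcohol of the iodo-tetrahydropyran | OC[C@@H](C)[C@H]1O[C@@H](CI)[C@@H](C)[C@@H](O)[C@@H]1C | intermediate
7 | (2R,3R,4S,5R,6R)-2,4,6-trimethyloct-7-ene-1,3,5-triol (C7 CH2OH to C13 vinyl; C8–C12 as in the target) | OC[C@@H](C)[C@@H](O)[C@@H](C)[C@H](O)[C@H](C)C=C | intermediate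
8 | triol 7 with the primary (C7) hydroxyl as N,N-diisopropylcarbamate | CC(C)N(C(C)C)C(=O)OC[C@@H](C)[C@@H](O)[C@@H](C)[C@H](O)[C@H](C)C=C | intermediate
9 | carbamate 8 with the C9/C11 anti-diol as isopropylidene acetal (2,2,5-trimethyl-1,3-dioxane, 4,6-trans) | CC(C)N(C(C)C)C(=O)OC[C@@H](C)[C@H]1OC(C)(C)O[C@@H]([C@@H]1C)[C@H](C)C=C | intermediate
10 | ethanol | CCO | starting material
11 | ethyl N,N-diisopropylcarbamate | CCOC(=O)N(C(C)C)C(C)C | intermediate
12 | ethynyl(trimethyl)silane | C#C[Si](C)(C)C | starting material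
13 | lithium (trimethylsilyl)acetylide, not isolated | [Li]C#C[Si](C)(C)C | intermediate
14 | 4,4,5,5-tetramethyl-2-[(trimethylsilyl)ethynyl]-1,3,2-dioxaborolane | C[Si](C)(C)C#CB1OC(C)(C)C(C)(C)O1 | intermediate
15 | (R)-1-lithioethyl N,N-diisopropylcarbamate, (+)-sparteine complex, not isolated | C[C@@H]([Li])OC(=O)N(C(C)C)C(C)C | intermediate
16 | lithium boronate (ate) complex of 15 and 14, not isolated | [Li+].C[C@H](OC(=O)N(C(C)C)C(C)C)[B-]1(C#C[Si](C)(C)C)OC(C)(C)C(C)(C)O1 | intermediate
17 | (S)-4,4,5,5-tetramethyl-2-[4-(trimethylsilyl)but-3-yn-2-yl]-1,3,2-dioxaborolane (C4–C6 with the 6-methyl) | C[Si](C)(C)C#C[C@H](C)B1OC(C)(C)C(C)(C)O1 | intermediate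
18 | (S)-C7-lithio derivative of 9, (−)-sparteine complex, not isolated | CC(C)N(C(C)C)C(=O)O[C@@H]([Li])[C@@H](C)[C@H]1OC(C)(C)O[C@@H]([C@@H]1C)[C@H](C)C=C | intermediate
19 | lithium boronate (ate) complex of 18 and 17, not isolated | [Li+].C[Si](C)(C)C#C[C@H](C)[B-]1(OC(C)(C)C(C)(C)O1)[C@H](OC(=O)N(C(C)C)C(C)C)[C@@H](C)[C@H]2OC(C)(C)O[C@@H]([C@@H]2C)[C@H](C)C=C | intermediate
20 | C4–C13 chain: 4-SiMe3 alkyne, 6-Me, 7-B(pin), C9/C11 acetonide, C13 vinyl; C6–C12 arranged as in the target with boron in place of the 7-oxygen | C[Si](C)(C)C#C[C@H](C)[C@H](B1OC(C)(C)C(C)(C)O1)[C@@H](C)[C@H]2OC(C)(C)O[C@@H]([C@@H]2C)[C@H](C)C=C | intermediate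
21 | 1,2,4-trioxolane (ozonide) of 20 at the vinyl group, epimers at the ring carbon, not isolated | C[Si](C)(C)C#C[C@H](C)[C@H](B1OC(C)(C)C(C)(C)O1)[C@@H](C)[C@H]2OC(C)(C)O[C@@H]([C@@H]2C)[C@H](C)C3OCOO3 | intermediate
22 | C13 aldehyde (vinyl of 20 cleaved to CHO) | C[Si](C)(C)C#C[C@H](C)[C@H](B1OC(C)(C)C(C)(C)O1)[C@@H](C)[C@H]2OC(C)(C)O[C@@H]([C@@H]2C)[C@H](C)C=O | intermediate
23 | (E)-2-methylpent-2-enoic acid | CC/C=C(\C)C(=O)O | starting material
24 | (E)-2-methylpent-2-enoic pivalic anhydride, not isolated | CC/C=C(\C)C(=O)OC(=O)C(C)(C)C | intermediate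
25 | (S)-4-isopropyl-3-[(E)-2-methylpent-2-enoyl]-1,3-oxazolidin-2-one | CC/C=C(\C)C(=O)N1[C@@H](C(C)C)COC1=O | intermediate
26 | (S)-3-[(1E,3E)-1-(tert-butyldimethylsilyloxy)-2-methylpenta-1,3-dien-1-yl]-4-isopropyl-1,3-oxazolidin-2-one | C/C=C/C(C)=C(/O[Si](C)(C)C(C)(C)C)N1[C@@H](C(C)C)COC1=O | intermediate
27 | C4–C17 imide: as 22 with the CHO converted to C13(OH)–C14(Me)–C15H=C16(Me)–C17(=O)–oxazolidinone (15E; 13-OH/14-Me anti) | C[Si](C)(C)C#C[C@H](C)[C@H](B1OC(C)(C)C(C)(C)O1)[C@@H](C)[C@H]2OC(C)(C)O[C@@H]([C@@H]2C)[C@H](C)[C@@H](O)[C@@H](C)/C=C(\C)C(=O)N3[C@@H](C(C)C)COC3=O | intermediate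
28 | C4–C17 alkyne acid: terminal alkyne, 7-OH and 13-OH free, C9/C11 acetonide, (15E)-2-methylenoic acid; C6–C14 as in the target | C#C[C@H](C)[C@H](O)[C@@H](C)[C@H]1OC(C)(C)O[C@@H]([C@@H]1C)[C@H](C)[C@@H](O)[C@@H](C)/C=C(\C)C(=O)O | intermediate
29 | 3-methylbut-3-en-2-one | CC(=O)C(C)=C | starting material
30 | 2-methyl-3-(triisopropylsilyloxy)buta-1,3-diene | C=C(C)C(=C)O[Si](C(C)C)(C(C)C)C(C)C | intermediate
31 | 1,4-benzoquinone | O=C1C=CC(=O)C=C1 | starting material
32 | cis-4a,5,8,8a-tetrahydro-6-methyl-7-(triisopropylsilyloxy)naphthalene-1,4-dione (racemic), not isolated | O=C1C=CC(=O)[C@@H]2CC(C)=C(O[Si](C(C)C)(C(C)C)C(C)C)C[C@H]12 | intermediate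
33 | 6-methyl-7-(triisopropylsilyloxy)naphthalene-1,4-dione | O=C1C=CC(=O)c2cc(O[Si](C(C)C)(C(C)C)C(C)C)c(C)cc12 | intermediate
34 | 2-amino-7-methyl-6-(triisopropylsilyloxy)naphthalene-1,4-dione | NC1=CC(=O)c2cc(O[Si](C(C)C)(C(C)C)C(C)C)c(C)cc2C1=O | intermediate
35 | prop-2-yn-1-ol | C#CCO | starting material
36 | (Z)-3-(bromomagnesio)-2-methylprop-2-en-1-olate magnesium bromide, not isolated | Br[Mg]/C=C(/C)CO[Mg]Br | intermediate
37 | (Z)-3-iodo-2-methylprop-2-en-1-ol | I/C=C(/C)CO | intermediate
38 | (Z)-3-iodo-2-methylprop-2-enoic acid | I/C=C(/C)C(=O)O | intermediate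
39 | (Z)-3-iodo-2-methylprop-2-enoyl chloride, not isolated | I/C=C(/C)C(Cl)=O | intermediate
40 | (Z)-3-iodo-2-methyl-N-[7-methyl-1,4-dioxo-6-(triisopropylsilyloxy)-1,4-dihydronaphthalen-2-yl]prop-2-enamide | I/C=C(/C)C(=O)NC1=CC(=O)c2cc(O[Si](C(C)C)(C(C)C)C(C)C)c(C)cc2C1=O | intermediate
41 | (E)-C4-tributylstannyl alkene from 28 (Bu3Sn–C4H=C5H–), not isolated | CCCC[Sn](CCCC)(CCCC)/C=C/[C@H](C)[C@H](O)[C@@H](C)[C@H]1OC(C)(C)O[C@@H]([C@@H]1C)[C@H](C)[C@@H](O)[C@@H](C)/C=C(\C)C(=O)O | intermediate
42 | protected target: full C1–C17 chain (2Z,4E,15E) on the aminoquinone, with C9/C11 acetonide and aryl O-triisopropylsilyl | C/C(=C/C=C/[C@H](C)[C@H](O)[C@@H](C)[C@H]1OC(C)(C)O[C@@H]([C@@H]1C)[C@H](C)[C@@H](O)[C@@H](C)/C=C(\C)C(=O)O)C(=O)NC2=CC(=O)c3cc(O[Si](C(C)C)(C(C)C)C(C)C)c(C)cc3C2=O | intermediate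
43 | CNP0489037.1: (2Z,4E,6S,7S,8R,9R,10R,11R,12R,13S,14S,15E)-7,9,11,13-tetrahydroxy-1-[(6-hydroxy-7-methyl-1,4-dioxonaphthalen-2-yl)amino]-2,6,8,10,12,14,16-heptamethyl-1-oxoheptadeca-2,4,15-trien-17-oic acid (target numbering) | C/C(=C/C=C/[C@H](C)[C@H](O)[C@@H](C)[C@@H](O)[C@@H](C)[C@H](O)[C@H](C)[C@@H](O)[C@@H](C)/C=C(\C)C(=O)O)C(=O)NC1=CC(=O)c2cc(O)c(C)cc2C1=O | target

**Step count**

Total: 23 steps. Longest linear sequence: 12 steps (1, 2, 3, 4, 5, 6, 10, 11, 14, 15, 22, 23).

**Three steps most likely to fail, with fallbacks**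

Step 10 (the proposed new step). Two α-branched partners must form the ate complex and the propargylic carbon must migrate cleanly. The fallback uses known chemistry and sets out from 9. LiAlH4 in THF at reflux removes the carbamate to give the primary alcohol F1, and Dess–Martin periodinane gives the aldehyde F2. Marshall anti-propargylation of F2 follows, using (R)-but-3-yn-2-yl methanesulfonate F3 (from (R)-but-3-yn-2-ol, MsCl, Et3N) with Pd(OAc)2, PPh3 and InI in THF–HMPA. It gives the homopropargylic alcohol F4 with 6-Me/7-OH anti and 7-OH syn to 8-Me. Et3SiOTf/2,6-lutidine gives the silyl ether F5 and ozonolysis gives the aldehyde F6. The vinylogous aldol of step 14 with 26 gives the imide F7, and LiOH/H2O2 gives the acid F8. AcOH–THF–H2O then removes the triethylsilyl group, and the route is rejoined at 28.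

Step 18. Azide may add at C3 as well as C2. The fallback sets out from 33. CeCl3·7H2O-promoted conjugate addition of 2,4-dimethoxybenzylamine in EtOH under air is used, a bulkier amine whose addition is steered by the Lewis acid bound at the more basic C1 carbonyl. It gives the 2-(2,4-dimethoxybenzylamino)quinone F9, regioisomers being separable at this stage. TFA/Et3SiH in CH2Cl2 removes the benzyl group, and the route is rejoined at 34.

Step 22. The one-pot hydrostannation may give some internal stannane, and the quinone amide is a delicate Stille partner. The fallback sets out from 28. Copper-catalysed protoboration (B2pin2, CuCl, Xantphos, NaOtBu, MeOH, THF, rt) gives the isolable (E)-alkenyl pinacol boronate F10, which can be purified from any regioisomer. Suzuki–Miyaura coupling of F10 with 40 (Pd(dppf)Cl2, K3PO4, THF–H2O, rt) rejoins the route at 42.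

**Further compounds**

F1 | step 10 | C7 primary alcohol (carbamate of 9 removed) | OC[C@@H](C)[C@H]1OC(C)(C)O[C@@H]([C@@H]1C)[C@H](C)C=C
F2 | step 10 | C7 aldehyde from F1 | O=C[C@@H](C)[C@H]1OC(C)(C)O[C@@H]([C@@H]1C)[C@H](C)C=C
F3 | step 10 | (R)-but-3-yn-2-yl methanesulfonate | C#C[C@@H](C)OS(C)(=O)=O
F4 | step 10 | homopropargylic alcohol (terminal alkyne, 6-Me, 7-OH, acetonide, C13 vinyl) | C#C[C@H](C)[C@H](O)[C@@H](C)[C@H]1OC(C)(C)O[C@@H]([C@@H]1C)[C@H](C)C=C
F5 | step 10 | 7-O-triethylsilyl ether of F4 | C#C[C@H](C)[C@H](O[Si](CC)(CC)CC)[C@@H](C)[C@H]1OC(C)(C)O[C@@H]([C@@H]1C)[C@H](C)C=C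
F6 | step 10 | C13 aldehyde from F5 | C#C[C@H](C)[C@H](O[Si](CC)(CC)CC)[C@@H](C)[C@H]1OC(C)(C)O[C@@H]([C@@H]1C)[C@H](C)C=O
F7 | step 10 | vinylogous aldol adduct of F6 (C17 oxazolidinone imide) | C#C[C@H](C)[C@H](O[Si](CC)(CC)CC)[C@@H](C)[C@H]1OC(C)(C)O[C@@H]([C@@H]1C)[C@H](C)[C@@H](O)[C@@H](C)/C=C(\C)C(=O)N2[C@@H](C(C)C)COC2=O
F8 | step 10 | 7-O-triethylsilyl alkyne acid | C#C[C@H](C)[C@H](O[Si](CC)(CC)CC)[C@@H](C)[C@H]1OC(C)(C)O[C@@H]([C@@H]1C)[C@H](C)[C@@H](O)[C@@H](C)/C=C(\C)C(=O)O
F9 | step 18 | 2-[(2,4-dimethoxybenzyl)amino]-7-methyl-6-(triisopropylsilyloxy)naphthalene-1,4-dione | COc1ccc(CNC2=CC(=O)c3cc(O[Si](C(C)C)(C(C)C)C(C)C)c(C)cc3C2=O)c(OC)c1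
F10 | step 22 | (E)-C4 alkenyl pinacol boronate from 28 | CC1(C)OB(/C=C/[C@H](C)[C@H](O)[C@@H](C)[C@H]2OC(C)(C)O[C@@H]([C@@H]2C)[C@H](C)[C@@H](O)[C@@H](C)/C=C(\C)C(=O)O)OC1(C)C
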